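14.3% of the charge is the mean reading of complex with two exchanged over the last three north-west readings, beside a mean of 14.3% of starting complex. Tuesday's repeats that recipe, while the other flasks change how one reagent goes in.

| flask | starting complex | incoming ligand | remark | time |
|---|---|---|---|---|
| north-west | 20 mM | 30 mM | run made earlier |  |
| north-east | 20 mM | 15 mM | run made earlier |  |
| south-east | 20 mM | 22 mM | run made earlier |  |
| east | 10 mM | 30 mM | run made earlier |  |
| Wednesday's | 20 mM | 30.0 mM (in portions, 5, over 12 h) | first portion at the start, last at 12 h | 30 h |
| Saturday's | 20 mM (fed, over 12 h) | 30.0 mM | all else is in the flask from the start; the feed brings no volume worth counting | 30 h |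
| Sunday's | 20 mM | 30.0 mM (fed, over 12 h) | all else is in the flask from the start; the feed brings no volume worth counting | 30 h |
| Tuesday's | 20 mM | 30.0 mM | everything together at the start | 30 h |

- north-west (time / h: complex with two exchanged / %, starting complex / %): 6.00: 18, 22; 12.0: 16, 16; 20.0: 15, 13; 25.0: 16, 17; 30.0: 12, 13
- north-east (time / h: complex with two exchanged / %, starting complex / %): 2.50: 9, 62; 8.00: 9, 44; 15.0: 8, 45; 20.0: 12, 46; 30.0: 11, 43
- south-east (time / h: complex with two exchanged / %, starting complex / %): 2.50: 8, 44; 8.00: 15, 34; 15.0: 12, 31; 20.0: 14, 32; 30.0: 12, 31
- east (time / h: complex with two exchanged / %, starting complex / %): 6.00: 11, 8; 12.0: 7, 3; 20.0: 2, 1; 25.0: 0, 2; 30.0: 1, 0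

(readings scatter by 2 percentage points)

* the flask with the highest amount of complex with two exchanged, in percent of the starting complex charged ("all alike" if they lie within 1.5 percentage points) (Wednesday's / Saturday's / Sunday's / Tuesday's / all alike)
* final complex with two exchanged, as a percentage of the starting complex charged, in Wednesday's
* final complex with two exchanged, as a percentage of the starting complex charged, in Saturday's
* final complex with two exchanged, as a percentage of the starting complex charged, in Sunday's
* final complex with two exchanged, as a percentage of the starting complex charged, in Tuesday's



We follow one molecule, in fractions of the charge. We count one incoming ligand for the first exchange, one more for the second and one more again for the third. So if the ligand is spent and nothing waits in between, the ligand charged minus the complex lost, a surplus of 0.643 in the north-west run, equals the complex with two exchanged plus the complex with three exchanged counted for two. That puts 0.250 at three exchanged, and 0.636 is then the third-exchange chance, the share of molecules past the second exchange that take the third, a branching ratio read with the scatter of the readings. The complex with two exchanged is the surplus times (1 − chance)/(1 + chance). For Wednesday's we hold this chance: with as much starting complex left as in the north-west run we get a top of 14.3%, and with none left the surplus falls to 0.500 and we get a bottom of 11.1%.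

The forecast holds that “dosing ligand doesn't change selectivity”, and gives 14% for Wednesday's, at our top, with 10.5% for Saturday's, 14% for Sunday's, 14% for Tuesday's and all alike as its label.

The flasks give 7.65% for Wednesday's, below our bracket, 14.1% for Saturday's, 8.72% for Sunday's and 16.0% for Tuesday's, so the highest is Tuesday's.

    starting complex + incoming ligand ⇌ leaving ligand + complex with one exchanged (K = 0.400, k = 34.0 /M/h)
    complex with one exchanged → side product (k = 0.280 /h)
    complex with one exchanged + incoming ligand ⇌ leaving ligand + complex with two exchanged (K = 37.0, k = 34.0 /M/h)
    complex with two exchanged + incoming ligand ⇌ leaving ligand + complex with three exchanged (K = 0.380, k = 52.0 /M/h)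
    leaving ligand → by-product carried off (k = 1.60 /h)

Wednesday's ends with a surplus of 0.528, which at our 0.636 gives 11.8%, but its own third-exchange chance stands at 0.747, higher. The neighbour of Wednesday's with 8.0 mM of starting complex has 3.75 equiv of incoming ligand and ends with 0% of starting complex, a surplus of 0.984 and a third-exchange chance of 1.00, and its complex with two exchanged stands at 0.0162%.

The runs are calculated with made-up constants, noise included.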